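**Retrosynthetic overview**
1. Target 15 ⇐ methanolysis of aryl lactone 14; the lactone masks the ester and the C7–OH through the synthesis.
2. cis-2,3-Dimethyl pair ⇐ face-selective hydrogenation of the exo-methylene ketone 13.
3. Key C4–C3 bond ⇐ carbene-catalysed intramolecular hydroacylation of aldehyde 11: the formyl carbon reacts as an acyl anion equivalent (Breslow intermediate) with the tethered alkyne.
4. 11 ⇐ ortho-formylation and C-prenylation of lactone 6; 6 ⇐ enantioselective annulation of (E)-hex-2-enal onto mono-ether 3, itself from phloroglucinol and (S)-but-3-yn-2-ol (Mitsunobu).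
5. Ring order: benzene ring bought; lactone ring (step 2); pyranone ring (step 5); lactone ring opened last (step 7).

Assumption: the (5aS,10bR) triazolium salt of step 2 is taken to give the 4R lactone by analogy with related annulations; if a first run gives 4S, its mirror-image salt is used and nothing else changes.

**Route**

Step 1
Reactants: 1 phloroglucinol (benzene-1,3,5-triol); 2 (S)-but-3-yn-2-ol
Product: 3 5-{[(2R)-but-3-yn-2-yl]oxy}benzene-1,3-diol
Conditions: PPh3 (1.2 eq), DIAD (1.2 eq), THF, 0 °C, 15 min (betaine first); then 2 (1.0 eq), 1 (3 eq), 0 → 25 °C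
Reagents that add atoms: none
Why: Mitsunobu etherification: SN2 displacement at the activated propargylic carbon inverts (S)-2 to the (R)-ether, the future C2 of the chromanone; excess symmetric triol keeps the reaction at the mono-ether, and pre-forming the betaine keeps the azo ester away from the electron-rich ring.

Step 2
Reactants: 3 5-{[(2R)-but-3-yn-2-yl]oxy}benzene-1,3-diol; 4 (E)-hex-2-enal
Product: 6 (4R)-5-{[(2R)-but-3-yn-2-yl]oxy}-7-hydroxy-4-propylchroman-2-one, via unsaturated acyl azolium 5 (not isolated)
Conditions: 3 (1.3 eq), 4 (1.0 eq), (5aS,10bR)-2-mesityl-5a,10b-dihydro-4H,6H-indeno[2,1-b][1,2,4]triazolo[4,3-d][1,4]oxazin-2-ium chloride (10 mol%), iPr2NEt (20 mol%), 3,3',5,5'-tetra-tert-butyl-4,4'-diphenoquinone (1.2 eq), toluene, 25 °C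
Reagents that add atoms: none
Why: Proposed new method: the carbene adds to 4, the quinone oxidises the Breslow intermediate to acyl azolium 5, the phenol of 3 adds to its carbonyl group and a Coates–Claisen-type [3,3] shift (or direct conjugate addition) forms the aryl–C bond at a ring carbon ortho to the ether and para to the second OH, then lactonisation frees the catalyst; the chiral triazolium shields one face of the enoyl unit and so sets C4; closest known reaction type: enantioselective carbene-catalysed oxidative annulation of enals with naphthols and other stable enols; the 5-hydroxy-7-alkoxy regioisomer and any bis-annulated material are removed by chromatography.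

Step 3
Reactants: 6 (4R)-5-{[(2R)-but-3-yn-2-yl]oxy}-7-hydroxy-4-propylchroman-2-one; 7 prenyl bromide (1-bromo-3-methylbut-2-ene)
Product: 9 (4R)-5-{[(2R)-but-3-yn-2-yl]oxy}-7-hydroxy-8-(3-methylbut-2-en-1-yl)-4-propylchroman-2-one, via ring-opened hydroxy acid 8 (not isolated)
Conditions: 10% aq KOH (4 eq), 0 °C; 7 (1.1 eq), 0 → 25 °C; then 2 M HCl to pH 2, 25 °C
Reagents that add atoms: none
Why: Nuclear C-prenylation of a phloroglucinol-type phenoxide in water: KOH opens the lactone, the one ring carbon lying between two phenoxide oxygens is the most nucleophilic and takes the prenyl group (water favours C- over O-alkylation), and acid closes the lactone again onto the only OH next to the side chain; no stereocenter is touched, and a modest yield is expected.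

Step 4
Reactants: 9 (4R)-5-{[(2R)-but-3-yn-2-yl]oxy}-7-hydroxy-8-(3-methylbut-2-en-1-yl)-4-propylchroman-2-one
Product: 11 (4R)-5-{[(2R)-but-3-yn-2-yl]oxy}-7-hydroxy-8-(3-methylbut-2-en-1-yl)-2-oxo-4-propylchromane-6-carbaldehyde, via hydroxymethyl phenol 10 (not isolated)
Conditions: MgCl2 (2 eq), Et3N (4 eq), (CH2O)n (6 eq), MeCN, 80 °C; 1 M HCl work-up
Reagents that add atoms: formaldehyde (used as paraformaldehyde), C=O
Why: Casnati–Skattebøl ortho-formylation: the magnesium phenoxide delivers formaldehyde to the single free ring position, which is ortho to the OH, and intermediate 10 is oxidised in the flask by hydride transfer to a second formaldehyde; alkyne, prenyl group and both stereocenters are spectators.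

Step 5
Reactants: 11 (4R)-5-{[(2R)-but-3-yn-2-yl]oxy}-7-hydroxy-8-(3-methylbut-2-en-1-yl)-2-oxo-4-propylchromane-6-carbaldehyde
Product: 13 (2R,10R)-5-hydroxy-2-methyl-3-methylidene-6-(3-methylbut-2-en-1-yl)-10-propyl-2,3,9,10-tetrahydro-4H,8H-pyrano[2,3-f]chromene-4,8-dione, via Breslow intermediate 12 (not isolated)
Conditions: 3-mesityl-5,6,7,8-tetrahydro-4H-cyclohepta[d][1,3]thiazol-3-ium perchlorate (10 mol%), K2CO3 (20 mol%), THF, 70 °C; short silica plug, used at once
Reagents that add atoms: none
Why: Proposed new method: the carbene adds to the formyl group to give Breslow intermediate 12, in which the former carbonyl carbon is a nucleophile (acyl anion equivalent); it attacks the internal alkyne carbon in a 6-exo, Conia-ene-like transition state while the enol O–H goes to the terminal carbon, and loss of the carbene gives the exo-methylene ketone; closest known reaction type: carbene-catalysed intramolecular hydroacylation of unactivated alkynes in 2-(propargyloxy)benzaldehydes to 3-alkylidenechroman-4-ones (new here: a terminal alkyne with a propargylic methyl group, a free chelated ortho-OH and an aryl lactone); no stereocenter is formed, C2 and C10 are untouched, and the sp2 C3 cannot yet epimerise.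

Step 6
Reactants: 13 (2R,10R)-5-hydroxy-2-methyl-3-methylidene-6-(3-methylbut-2-en-1-yl)-10-propyl-2,3,9,10-tetrahydro-4H,8H-pyrano[2,3-f]chromene-4,8-dione
Product: 14 (2R,3S,10R)-5-hydroxy-2,3-dimethyl-6-(3-methylbut-2-en-1-yl)-10-propyl-2,3,9,10-tetrahydro-4H,8H-pyrano[2,3-f]chromene-4,8-dione
Conditions: H2 (1 atm), RhCl(PPh3)3 (5 mol%), benzene/EtOH 1:1, 25 °C
Reagents that add atoms: none
Why: Homogeneous syn-hydrogenation with RhCl(PPh3)3: the 1,1-disubstituted exocyclic alkene is reduced much faster than the trisubstituted prenyl alkene; allylic 1,3-strain holds the C2 methyl pseudo-axial, hydrogen is delivered to C3 from the opposite face, so the new C3 methyl ends up cis to the C2 methyl (3S), and the neutral medium does not epimerise this kinetic cis isomer.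

Step 7
Reactants: 14 (2R,3S,10R)-5-hydroxy-2,3-dimethyl-6-(3-methylbut-2-en-1-yl)-10-propyl-2,3,9,10-tetrahydro-4H,8H-pyrano[2,3-f]chromene-4,8-dione
Product: 15 methyl (3R)-3-[(2R,3S)-5,7-dihydroxy-2,3-dimethyl-6-(3-methylbut-2-en-1-yl)-4-oxo-3,4-dihydro-2H-chromen-8-yl]hexanoate
Conditions: MeOH (solvent), H2SO4 (5 mol%), 25–40 °C; NaHCO3 before concentration
Reagents that add atoms: methanol, CO
Why: Acid-catalysed transesterification (methanolysis of the aryl lactone): the large excess of methanol drives ring opening to the methyl ester and the free C7–OH; dilute acid at this temperature should neither enolise the chelated ketone nor cyclise the prenyl group, and neutralising before concentration prevents re-lactonisation.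

**Compound list**
1 | phloroglucinol (benzene-1,3,5-triol) | Oc1cc(O)cc(O)c1 | starting material
2 | (S)-but-3-yn-2-ol | C[C@H](O)C#C | starting material
3 | 5-{[(2R)-but-3-yn-2-yl]oxy}benzene-1,3-diol | C#C[C@@H](C)Oc1cc(O)cc(O)c1 | intermediate
4 | (E)-hex-2-enal | CCC/C=C/C=O | starting material
5 | unsaturated acyl azolium: cation of the step 2 catalyst carrying the (E)-hex-2-enoyl group on its carbene carbon, shown as chloride (not isolated) | Cc1cc(C)c(c(C)c1)[n+]1c(C(=O)/C=C/CCC)n2c(n1)CO[C@H]1Cc3ccccc3[C@@H]21.[Cl-] | intermediate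
6 | (4R)-5-{[(2R)-but-3-yn-2-yl]oxy}-7-hydroxy-4-propylchroman-2-one | CCC[C@@H]1CC(=O)Oc2cc(O)cc(O[C@H](C)C#C)c21 | intermediate
7 | prenyl bromide (1-bromo-3-methylbut-2-ene) | CC(C)=CCBr | starting material
8 | (3R)-3-[6-{[(2R)-but-3-yn-2-yl]oxy}-2,4-dihydroxy-3-(3-methylbut-2-en-1-yl)phenyl]hexanoic acid (not isolated) | CCC[C@H](CC(=O)O)c1c(O)c(CC=C(C)C)c(O)cc1O[C@H](C)C#C | intermediate
9 | (4R)-5-{[(2R)-but-3-yn-2-yl]oxy}-7-hydroxy-8-(3-methylbut-2-en-1-yl)-4-propylchroman-2-one | CCC[C@@H]1CC(=O)Oc2c(CC=C(C)C)c(O)cc(O[C@H](C)C#C)c21 | intermediate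
10 | (4R)-5-{[(2R)-but-3-yn-2-yl]oxy}-7-hydroxy-6-(hydroxymethyl)-8-(3-methylbut-2-en-1-yl)-4-propylchroman-2-one (not isolated) | CCC[C@@H]1CC(=O)Oc2c(CC=C(C)C)c(O)c(CO)c(O[C@H](C)C#C)c21 | intermediate
11 | (4R)-5-{[(2R)-but-3-yn-2-yl]oxy}-7-hydroxy-8-(3-methylbut-2-en-1-yl)-2-oxo-4-propylchromane-6-carbaldehyde | CCC[C@@H]1CC(=O)Oc2c(CC=C(C)C)c(O)c(C=O)c(O[C@H](C)C#C)c21 | intermediate
12 | Breslow intermediate: enaminol of 11 in which the former formyl carbon carries OH and is doubly bonded to C2 of 3-mesityl-5,6,7,8-tetrahydro-4H-cyclohepta[d][1,3]thiazol-2-ylidene (not isolated) | CCC[C@@H]1CC(=O)Oc2c(CC=C(C)C)c(O)c(C(O)=C3SC4=C(CCCCC4)N3c3c(C)cc(C)cc3C)c(O[C@H](C)C#C)c21 | intermediate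
13 | (2R,10R)-5-hydroxy-2-methyl-3-methylidene-6-(3-methylbut-2-en-1-yl)-10-propyl-2,3,9,10-tetrahydro-4H,8H-pyrano[2,3-f]chromene-4,8-dione | CCC[C@@H]1CC(=O)Oc2c(CC=C(C)C)c(O)c3C(=O)C(=C)[C@@H](C)Oc3c21 | intermediate
14 | (2R,3S,10R)-5-hydroxy-2,3-dimethyl-6-(3-methylbut-2-en-1-yl)-10-propyl-2,3,9,10-tetrahydro-4H,8H-pyrano[2,3-f]chromene-4,8-dione | CCC[C@@H]1CC(=O)Oc2c(CC=C(C)C)c(O)c3C(=O)[C@@H](C)[C@@H](C)Oc3c21 | intermediate
15 | methyl (3R)-3-[(2R,3S)-5,7-dihydroxy-2,3-dimethyl-6-(3-methylbut-2-en-1-yl)-4-oxo-3,4-dihydro-2H-chromen-8-yl]hexanoate | CCC[C@H](CC(=O)OC)c1c(O)c(CC=C(C)C)c(O)c2c1O[C@H](C)[C@H](C)C2=O | target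

**Totals**
Total step count: 7. Longest linear sequence: 7 steps (1 → 15).

**Three steps most likely to fail, with fallbacks**

Step 5 (carbene hydroacylation). The base turns the chelated phenol into a phenoxide that deactivates the hindered aldehyde, and the exo-methylene ketone can be consumed by the carbene or isomerise to the chromone, which would erase C2. The fallback sets out from 11 and comes back at 13 by chelation-assisted rhodium hydroacylation: [RhCl(C8H12)]2 (2.5 mol%, C8H12 = cycloocta-1,5-diene), Fe(C5H4PPh2)2 (5 mol%), Na2CO3 (10 mol%), toluene, 80 °C. The ortho phenoxide binds monovalent rhodium and the formyl C–H adds oxidatively to give an acyl hydride of trivalent rhodium. This is again an acyl anion equivalent, but made without a free carbene; it adds across the tethered alkyne and reductively eliminates to 13. Here the free OH is the directing group rather than a liability. The fallback makes no compound outside the list (F0).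

Step 2 (annulation). The phenol class is untested with acyl azolium ions, the [3,3] pathway may also deliver the side chain between the two OH groups, and the sense and level of induction with a β-alkyl enal must be checked. The fallback sets out from 3 (with 4) and comes back at 6 by iminium-ion Friedel–Crafts alkylation: (S)-2-[diphenyl(trimethylsilyloxy)methyl]pyrrolidine (20 mol%), PhCO2H (20 mol%), toluene, 0 °C. The neutral phenol attacks the iminium ion of 4 as in an electrophilic aromatic substitution, at the carbon para to one OH and ortho to the ether. That is the position 5-alkoxyresorcinols choose in Vilsmeier and Pechmann reactions. The catalyst shields one face, and the (S)-amine is expected to give 4R by the usual model. The neighbouring OH closes onto the aldehyde to give the lactol (4R)-5-{[(2R)-but-3-yn-2-yl]oxy}-4-propylchromane-2,7-diol F1. Buffered pyridinium chlorochromate, [C5H5NH][CrO3Cl], with NaOAc in CH2Cl2 then oxidises F1 to 6.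

Step 3 (C-prenylation). O-prenylation, attack at the other free ring carbon, double alkylation and ester formation at the carboxylate all compete, so the yield may be low. The fallback sets out from 6 and comes back at 9 by O-alkylation followed by a sigmatropic shift. Pd(PPh3)4 (zerovalent palladium, 2 mol%) and tert-butyl 2-methylbut-3-en-2-yl carbonate in THF at 0 °C give the tertiary allyl ether (4R)-5-{[(2R)-but-3-yn-2-yl]oxy}-7-[(2-methylbut-3-en-2-yl)oxy]-4-propylchroman-2-one F2. Heating F2 in toluene at 110 °C brings about the aromatic Claisen rearrangement, which delivers the prenyl group with allylic inversion to C8 (para to the ether oxygen) and gives 9. The C6 isomer is removed, and the propargyl ether does not rearrange at this temperature.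

**Further compounds**
F0 | step 5 | none | none
F1 | step 2 | (4R)-5-{[(2R)-but-3-yn-2-yl]oxy}-4-propylchromane-2,7-diol (lactol, mixture at C2) | CCC[C@@H]1CC(O)Oc2cc(O)cc(O[C@H](C)C#C)c21
F2 | step 3 | (4R)-5-{[(2R)-but-3-yn-2-yl]oxy}-7-[(2-methylbut-3-en-2-yl)oxy]-4-propylchroman-2-one | CCC[C@@H]1CC(=O)Oc2cc(OC(C)(C)C=C)cc(O[C@H](C)C#C)c21
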